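## Structural features

The target is 15-acetoxylabd-8(17)-en-18-oic acid: a trans-fused decalin (rings A and B) with an exocyclic methylene at C8 and, at C9, an equatorial five-carbon chain that carries a methyl-bearing stereocentre (C13, S) and a primary acetate at C15. Four ring stereocentres are contiguous (C4–C5–C10–C9); C4 and C10 are quaternary, their methyl groups are 1,3-diaxial on the β face, and H5 and H9 are α. C4 carries the β-methyl group (C19), the α (equatorial) carboxyl carbon (C18) and the ring bonds to C3 and C5. C13 is separated from the ring by two methylene groups, so it cannot be set by relay and has to come from an enantiopure building block. Fragile points are the 8(17)-alkene (acid moves it into the ring), the primary acetate (bases and nucleophiles), the neopentyl carboxyl group (hard to release from an ester, so it is best carried as the aldehyde and oxidised late) and C9, which can epimerise while C8 is a ketone. The real difficulty is the crowded C4 centre, with defined configuration next to C5 and 1,3 to C10. The key step uses the substituent set of C4 (methyl, C18, C3, C5): with C18 placed inside a seven-membered ring between C5 and C4, a C4–C18 epoxide contracts to ring A by a 1,2-shift of C5, so the hindered C4–C5 bond is made from a bond that already exists.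

## Logic of the disconnections

**25 from 23 (through 24).** The O15–acetyl bond is cut and O15 is carried as a silyl ether. An acetate would not survive the enolate, alkoxide and organometallic steps. One protecting group then serves from the first step to the last. The forward step must remove silicon and acetylate without touching the free C18 acid or the 8(17)-alkene.

**23 from 22.** The C8=C17 bond is cut back to the C8 ketone. The ketone is the handle for building ring B and for fixing C9, and the acid-sensitive alkene appears only at the end. The forward methylenation must be non-basic enough to leave C9 alone and must tolerate a free acid.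

**22 from 21.** C18 is taken back one oxidation level. The aldehyde is what the rearrangement delivers, and it has no α-hydrogen, so a chlorite oxidation has no competing enolisation.

**21 from 20 (key).** The C4–C5 bond is cut and the C5–C18 bond is restored, which turns ring A into a seven-membered ring with a C4–C18 epoxide. The quaternary centre is then reached from a trisubstituted alkene oxide instead of by alkylating a hindered carbon. The forward step must make C5 migrate, not the C18 hydride, and must start from the α-epoxide.

**20 from 19.** The two C–O bonds of the oxirane are cut. The forward epoxidation must come from the α face, anti to the C10 methyl group.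

**19 from 17 (through 18).** The C18=C4 double bond is cut by retro-metathesis into a propenyl group on C5 and a 1,1-disubstituted alkene at the end of the C1–C3 chain. Ring A-homo then comes from two unhindered alkenes on a cyclohexanone. C9 is left to thermodynamic control once the trans-fused bicycle exists, and the forward equilibration must favour the equatorial chain.

**17 from 16.** The propenyl group is traced to an allyl group, because an allyl aldehyde is the practical partner for the enantioselective ring synthesis. The forward isomerisation must move only the monosubstituted alkene.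

**16 from 14 and 5 (through 15).** The C9–C11 bond is cut into the regiodefined C9 enolate and a primary iodide that carries C13. This joins the two chiral parts in one bond. The forward step is an alkylation of a hindered enolate with an unactivated electrophile.

**14 from 11 and 12 (through 13).** The C10–C1 bond is cut by retro-conjugate addition, leaving a 3-methylcyclohexenone whose only stereocentre is C5. The forward addition must be anti to the C5 substituent so that C20 ends β.

**11 from 9 (through 10).** The C10–C20 bond is cut and the C9=C10 unsaturation is removed, leaving a 4-substituted cyclohexenone. The forward pair is a methyl conjugate addition and a regiodefined dehydrogenation of the enol ether.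

**9 from 6 and 7 (through 8).** The C5–C6 bond (Michael) and the C9=C10 bond (aldol condensation) are cut. The only ring stereocentre is then set by catalysis from two achiral commercial liquids. The forward step must control the enamine face and must not epimerise the aldehyde α-centre before ring closure.

**5 from 1 (through 4, 3 and 2).** C13 with its two arms is taken from the chiral pool. In 1 the chain from oxygen to the alkene carbon has six carbons, one more than C15–C11, so plain alkene cleavage and alkylation would give a homologue. The alkene carbon is therefore oxidised to a carboxyl group and removed by iododecarboxylation, which gives the C11 iodide directly.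

## Other disconnections considered

**Alternative 1:** The cut removes C3–C4 and C5–C10 together, so that rings A and B come from one acyclic triene A2. In the forward sense A2, an (E)-diene tethered to an (E)-2-methylenoate, would undergo a thermal intramolecular Diels–Alder reaction to the bicyclic ester A1.
- In its favour: two rings, two C–C bonds and three stereocentres (C4, C5, C10) would form in one concerted step. The alkene geometries map onto the C4/C5 relationship, and there is no cation, so no question of migratory aptitude. On bonds and stereocentres per step it is better than the chosen plan.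
- Against it here: both new bonds end at fully substituted carbons (a diene terminus carrying methyl and tether, a trisubstituted dienophile), so high temperature is to be expected. Face and endo/exo control rest on C9 alone. A2 itself needs an enantioselective, geometry-controlled synthesis.
- After the key step: the Δ1 alkene, the ketal and the hindered methyl ester still have to be dealt with.
- Comparison: the chosen plan sets C10 early by a reliable anti conjugate addition and C4 by a stereospecific shift. It trades the reactivity risk of A2 for a hydride-versus-alkyl selectivity risk. Overall step count should be about equal.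

**Alternative 2:** The cut removes C1–C10 and C4–C5, so that ring A is added to a quinone. In the forward sense diene A5 and quinone A4 would combine by an endo Diels–Alder reaction to the cis-fused adduct A3.
- In its favour: A4 is cheap, the methoxy group steers regiochemistry, both quaternary centres and an oxygenated C18 arrive in one intermolecular step, and the endo rule fixes C4 relative to C10 without any migration issue. On certainty of the C4/C10 relationship and on the number of steps to a functionalised decalin it is better than the chosen plan.
- Against it here: the diene terminus C4 carries an inside methyl group, which disfavours the s-cis form. Absolute configuration would need a chiral Lewis acid. C5 has to be epimerised to the trans fusion, against two 1,3-diaxial methyl groups.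
- After the key step: the oxygens at C6, C7 and C9 must be removed or converted, the chain attached at C9 with control, C8 methylenated and C18 raised to the acid. The short key step is paid for afterwards.
- Comparison: the chosen plan has no surplus oxidation to remove and brings C13 in by one C–C bond. It should be clearly shorter, though its key step builds less.

**Alternative 3:** The cut removes C8–C9, so that ring B closes last on a ring A taken from the resin acid A7. In the forward sense the thionocarbonate A8 (both C9 epimers) would give a C9 radical with Bu3SnH, which adds 6-exo-dig to the C8 alkyne and yields ester A6.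
- In its favour: C4, C5 and C10 come from A7 with the correct absolute configuration, so no quaternary centre has to be built. On stereochemical security of ring A it is better than the chosen plan. The exocyclic methylene forms in the ring closure, which saves the methylenation, and the radical makes the C9 epimers converge.
- Against it here: the aromatic ring and ring B of A7 must be degraded to two differentiated arms on C5 and C10, which costs many oxidative steps. The C9–C11 bond must be made at a neopentyl position. The radical next to C10 may be reduced before it cyclises, tin has to be removed, and the hindered ester must be hydrolysed at the end.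
- Comparison: lower stereochemical risk than the chosen plan and an equal or better endgame, but a longer and more wasteful front end, so the chosen plan should win on step economy.

Key step: step 13

Remark: labdane numbering is used for all ring compounds (C18 is the carbon that ends as the carboxyl group; in 18–20 it is a member of the seven-membered ring), and 16–18 are carried as C9 epimer mixtures because the kinetic face of the alkylation is not secure; C9 is fixed in step 11.

## Route

Step 1
Reactants: 1 (S)-citronellol
Product: 2 (S)-tert-butyl[(3,7-dimethyloct-6-en-1-yl)oxy]dimethylsilane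
Conditions: TBSCl, imidazole, CH2Cl2, 0 °C to rt
Reagents that add atoms: tert-butyldimethylsilyl chloride, CC(C)(C)[Si](C)(C)Cl
Why: Silylation of an unhindered primary alcohol; the silyl ether tolerates every later basic, organometallic and Lewis acidic step and comes off only in step 16.

Step 2
Reactants: 2 (S)-tert-butyl[(3,7-dimethyloct-6-en-1-yl)oxy]dimethylsilane
Product: 4 (S)-6-(tert-butyldimethylsilyloxy)-4-methylhexanoic acid, via aldehyde 3 (not isolated)
Conditions: O3, MeCN/H2O (9:1), 0 °C; then NaClO2 (aq.), 0 °C to rt
Reagents that add atoms: ozone, [O-][O+]=O; sodium chlorite, [Na+].[O-]Cl=O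
Why: Ozonolysis in wet acetonitrile should give the aldehyde directly (water traps the carbonyl oxide), and chlorite oxidation (Pinnick type) in the same pot takes it to the acid while the hydrogen peroxide from the first stage scavenges hypochlorite. The stereocentre is two carbons from the reacting site.

Step 3
Reactants: 4 (S)-6-(tert-butyldimethylsilyloxy)-4-methylhexanoic acid
Product: 5 (R)-tert-butyl[(5-iodo-3-methylpentyl)oxy]dimethylsilane
Conditions: PhI(OAc)2, I2, cyclohexane, hν (tungsten lamp), reflux
Reagents that add atoms: iodine, II
Why: Suárez iododecarboxylation (a Hunsdiecker-type radical chain through the acyl hypoiodite): loss of CO2 gives a primary radical that iodine traps much faster than it can abstract hydrogen intramolecularly. This removes the surplus carbon and leaves the C11 iodide; the descriptor changes to R only through the priority rules.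

Step 4
Reactants: 6 pent-4-enal; 7 but-3-en-2-one
Product: 9 (S)-4-allylcyclohex-2-en-1-one, via keto aldehyde 8 (not isolated)
Conditions: (S)-2-[methoxy(diphenyl)methyl]pyrrolidine (5 mol %), ethyl 3,4-dihydroxybenzoate (20 mol %), neat, 4 °C; then LiOH, i-PrOH, rt
Reagents that add atoms: none
Why: Enamine-catalysed Michael addition followed by intramolecular aldol condensation (Robinson-type annulation): the E-enamine of 6 is attacked by 7 on the face away from the diphenyl(methoxy)methyl group, which sets C5 as S (H5 α in the labdane frame). Ring closure through the methyl ketone enolate should be faster than enolisation of the α-branched aldehyde.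

Step 5
Reactants: 9 (S)-4-allylcyclohex-2-en-1-one
Product: 10 trimethyl{[(3S,4S)-3-methyl-4-(prop-2-en-1-yl)cyclohex-1-en-1-yl]oxy}silane
Conditions: Me2CuLi, TMSCl, THF, −78 °C; Et3N
Reagents that add atoms: lithium dimethylcuprate, [Li+].C[Cu-]C; chlorotrimethylsilane, C[Si](C)(C)Cl
Why: Cuprate conjugate addition with in situ O-silylation; methyl enters anti to the allyl group, but this centre becomes sp2 again in step 6, so only the regiodefined enol ether matters.

Step 6
Reactants: 10 trimethyl{[(3S,4S)-3-methyl-4-(prop-2-en-1-yl)cyclohex-1-en-1-yl]oxy}silane
Product: 11 (S)-4-allyl-3-methylcyclohex-2-en-1-one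
Conditions: Pd(OAc)2 (1.1 equiv), MeCN, rt
Reagents that add atoms: none
Why: Saegusa–Ito oxidation: divalent palladium forms the C9-bound enolate, and the only β-hydrogen (on C10, syn to palladium when the metal enters anti to the methyl group) is eliminated. The double bond is therefore placed at C9=C10 and C5 is untouched.

Step 7
Reactants: 11 (S)-4-allyl-3-methylcyclohex-2-en-1-one; 12 5-bromo-2-methylpent-1-ene
Product: 14 trimethyl{[(3S,4S)-3-methyl-3-(4-methylpent-4-en-1-yl)-4-(prop-2-en-1-yl)cyclohex-1-en-1-yl]oxy}silane, via Grignard reagent 13 (not isolated)
Conditions: 12, Mg, THF, rt; then 11, CuBr·SMe2 (10 mol %), TMSCl, HMPA, THF, −78 to −40 °C; Et3N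
Reagents that add atoms: chlorotrimethylsilane, C[Si](C)(C)Cl
Why: Copper-catalysed, TMSCl-accelerated conjugate addition of a Grignard reagent to a β,β-disubstituted enone. A(1,2) strain with the C10 methyl group holds the allyl group pseudoaxial, and the nucleophile adds axially on the opposite (α) face, as in additions to 3,4-dialkylcyclohexenones; this makes C10 quaternary with C20 β and C1 α.

Step 8
Reactants: 14 trimethyl{[(3S,4S)-3-methyl-3-(4-methylpent-4-en-1-yl)-4-(prop-2-en-1-yl)cyclohex-1-en-1-yl]oxy}silane; 5 (R)-tert-butyl[(5-iodo-3-methylpentyl)oxy]dimethylsilane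
Product: 16 (3S,4S)-4-allyl-2-[(3S)-5-(tert-butyldimethylsilyloxy)-3-methylpentyl]-3-methyl-3-(4-methylpent-4-en-1-yl)cyclohexan-1-one (C2 epimers), via lithium enolate 15 (not isolated)
Conditions: MeLi, THF, 0 °C; then 5, HMPA, −78 to 0 °C
Reagents that add atoms: none
Why: Regiospecific lithium enolate generation from a silyl enol ether, then SN2 alkylation with a primary iodide. The C9–C11 bond forms only at C9 because the enolate is made without equilibration; the face of attack is left open and corrected in step 11.

Step 9
Reactants: 16 (3S,4S)-4-allyl-2-[(3S)-5-(tert-butyldimethylsilyloxy)-3-methylpentyl]-3-methyl-3-(4-methylpent-4-en-1-yl)cyclohexan-1-one (C2 epimers)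
Product: 17 (3S,4S)-2-[(3S)-5-(tert-butyldimethylsilyloxy)-3-methylpentyl]-3-methyl-3-(4-methylpent-4-en-1-yl)-4-[(E)-prop-1-en-1-yl]cyclohexan-1-one (C2 epimers)
Conditions: RuHCl(CO)(PPh3)3 (5 mol %), toluene, 80 °C
Reagents that add atoms: none
Why: Ruthenium hydride-catalysed alkene isomerisation (hydrometalation and β-hydride elimination) moves the monosubstituted allyl double bond by one position. The 1,1-disubstituted alkene inserts far more slowly, and a further shift towards C5 would need a hindered tertiary alkyl–ruthenium species. Either propenyl geometry serves in step 10.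

Step 10
Reactants: 17 (3S,4S)-2-[(3S)-5-(tert-butyldimethylsilyloxy)-3-methylpentyl]-3-methyl-3-(4-methylpent-4-en-1-yl)-4-[(E)-prop-1-en-1-yl]cyclohexan-1-one (C2 epimers)
Product: 18 (13S)-15-(tert-butyldimethylsilyloxy)-A-homo-17-norlabd-4(18)-en-8-one (5α-H; 10β-CH3; C9 epimers)
Conditions: second-generation Grubbs catalyst (5 mol %), CH2Cl2 (5 mM), 40 °C
Reagents that add atoms: none
Why: Ring-closing metathesis of a propenyl group with a 1,1-disubstituted alkene gives the trisubstituted cycloheptene and propene. The two alkene arms are gauche on the chair cyclohexanone (both equatorial), so the trans-fused seven-membered ring closes without strain.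

Step 11
Reactants: 18 (13S)-15-(tert-butyldimethylsilyloxy)-A-homo-17-norlabd-4(18)-en-8-one (5α-H; 10β-CH3; C9 epimers)
Product: 19 (13S)-15-(tert-butyldimethylsilyloxy)-A-homo-17-norlabd-4(18)-en-8-one (5α-H; 9α-H; 10β-CH3)
Conditions: NaOMe (0.3 equiv), MeOH, rt
Reagents that add atoms: none
Why: Base-mediated epimerisation through the C8 enolate under thermodynamic control. In the rigid trans-fused bicycle the 9α (axial) chain would be syn-axial to H5, H7 and H1, so the 9β (equatorial) chain of the natural series should dominate; C5 and C10 cannot enolise.

Step 12
Reactants: 19 (13S)-15-(tert-butyldimethylsilyloxy)-A-homo-17-norlabd-4(18)-en-8-one (5α-H; 9α-H; 10β-CH3)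
Product: 20 (13S)-4α,18α-epoxy-15-(tert-butyldimethylsilyloxy)-A-homo-17-norlabdan-8-one
Conditions: mCPBA, NaHCO3, CH2Cl2, 0 °C
Reagents that add atoms: 3-chloroperoxybenzoic acid, O=C(OO)c1cccc(Cl)c1
Why: Prilezhaev epoxidation of the only alkene. In the chair cycloheptene the axial C10 methyl group lies over the inner (β) face of the C18=C4 bond, so the peracid should approach from the α face; epoxidation of a trisubstituted alkene at 0 °C is much faster than Baeyer–Villiger oxidation of the ketone.

Step 13
Reactants: 20 (13S)-4α,18α-epoxy-15-(tert-butyldimethylsilyloxy)-A-homo-17-norlabdan-8-one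
Product: 21 (13S)-15-(tert-butyldimethylsilyloxy)-8-oxo-17-norlabdan-18-al
Conditions: MeAl(OAr)2 (Ar = 4-bromo-2,6-di-tert-butylphenyl, 2.5 equiv; from Me3Al and ArOH), CH2Cl2, −78 to −40 °C
Reagents that add atoms: none
Why: Meinwald (semipinacol-type) rearrangement: the aluminium aryloxide binds the oxirane oxygen, the C4–O bond ionises at the tertiary carbon, and the C18–C5 bond shifts to C4 while C18 becomes the aldehyde carbon. The closest known reaction type is the rearrangement of trisubstituted epoxides to α-quaternary aldehydes with bulky methylaluminium bis(aryloxides), including ring contraction of 1-methylcycloalkene oxides. Ring A is not closed end to end but by this 1,2-alkyl shift, which contracts the cycloheptane to the cyclohexane (seven to six). The new C4 stereocentre is controlled by the epoxide configuration from step 12: C5 arrives on the face opposite the departing α-oxygen (inversion at C4), which puts the methyl group β (cis to C20) and the formyl group α (equatorial), and C5 migrates with retention. The step needs C5 to migrate in preference to the C18 hydride; the bulk of the aryloxide ligands disfavours the hydride-shift transition state, the low temperature keeps the ion pair tight, and the seven-to-six contraction releases ring strain. One equivalent of the Lewis acid is held by the C8 ketone, hence the excess, and the aprotic, non-basic medium leaves C9 and the silyl ether alone.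

Step 14
Reactants: 21 (13S)-15-(tert-butyldimethylsilyloxy)-8-oxo-17-norlabdan-18-al
Product: 22 (13S)-15-(tert-butyldimethylsilyloxy)-8-oxo-17-norlabdan-18-oic acid
Conditions: NaClO2, NaH2PO4, 2-methyl-2-butene, t-BuOH/H2O, rt
Reagents that add atoms: sodium chlorite, [Na+].[O-]Cl=O
Why: Pinnick oxidation; the aldehyde has no α-hydrogen and the molecule contains no alkene at this stage, so the buffered chlorite has nothing else to attack.

Step 15
Reactants: 22 (13S)-15-(tert-butyldimethylsilyloxy)-8-oxo-17-norlabdan-18-oic acid
Product: 23 (13S)-15-(tert-butyldimethylsilyloxy)labd-8(17)-en-18-oic acid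
Conditions: Zn, CH2Br2, TiCl4, THF/CH2Cl2, 0 °C to rt (excess reagent)
Reagents that add atoms: dibromomethane, BrCBr
Why: Takai–Lombardo methylenation: the geminal zinc/titanium reagent is non-basic, so the hindered C8 ketone is methylenated without enolisation at C9. The carboxylic acid uses up one equivalent as an inert metal carboxylate.

Step 16
Reactants: 23 (13S)-15-(tert-butyldimethylsilyloxy)labd-8(17)-en-18-oic acid
Product: 25 (13S)-15-acetoxylabd-8(17)-en-18-oic acid (4β-CH3; 5α-H; 9α-H; 10β-CH3), via hydroxy acid 24 (not isolated)
Conditions: HF·pyridine, pyridine/THF, 0 °C to rt; then Ac2O, DMAP, rt; aq. NaHCO3, then pH 3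
Reagents that add atoms: acetic anhydride, CC(=O)OC(C)=O
Why: Fluoride desilylation followed by acetylation in the same pot; buffered HF does not move the exocyclic alkene. Any mixed anhydride at the hindered C18 acid should be hydrolysed at its acetyl carbonyl during the bicarbonate work-up, which returns the free acid.

## Compound list

1 | (S)-citronellol | CC(C)=CCC[C@H](C)CCO | starting material
2 | (S)-tert-butyl[(3,7-dimethyloct-6-en-1-yl)oxy]dimethylsilane | CC(C)=CCC[C@H](C)CCO[Si](C)(C)C(C)(C)C | intermediate
3 | (S)-6-(tert-butyldimethylsilyloxy)-4-methylhexanal | O=CCC[C@H](C)CCO[Si](C)(C)C(C)(C)C | intermediate (not isolated)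
4 | (S)-6-(tert-butyldimethylsilyloxy)-4-methylhexanoic acid | OC(=O)CC[C@H](C)CCO[Si](C)(C)C(C)(C)C | intermediate
5 | (R)-tert-butyl[(5-iodo-3-methylpentyl)oxy]dimethylsilane | ICC[C@H](C)CCO[Si](C)(C)C(C)(C)C | intermediate
6 | pent-4-enal | C=CCCC=O | starting material
7 | but-3-en-2-one (methyl vinyl ketone) | CC(=O)C=C | starting material
8 | (S)-5-oxo-2-(prop-2-en-1-yl)hexanal | O=C[C@H](CC=C)CCC(C)=O | intermediate (not isolated)
9 | (S)-4-allylcyclohex-2-en-1-one | O=C1CC[C@@H](CC=C)C=C1 | intermediate
10 | trimethyl{[(3S,4S)-3-methyl-4-(prop-2-en-1-yl)cyclohex-1-en-1-yl]oxy}silane | C[Si](C)(C)OC1=C[C@@H](C)[C@H](CC=C)CC1 | intermediate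
11 | (S)-4-allyl-3-methylcyclohex-2-en-1-one | O=C1CC[C@@H](CC=C)C(C)=C1 | intermediate
12 | 5-bromo-2-methylpent-1-ene | C=C(C)CCCBr | starting material
13 | (4-methylpent-4-en-1-yl)magnesium bromide | C=C(C)CCC[Mg]Br | intermediate (not isolated)
14 | trimethyl{[(3S,4S)-3-methyl-3-(4-methylpent-4-en-1-yl)-4-(prop-2-en-1-yl)cyclohex-1-en-1-yl]oxy}silane | C[Si](C)(C)OC1=C[C@@](C)(CCCC(C)=C)[C@H](CC=C)CC1 | intermediate
15 | lithium (3S,4S)-3-methyl-3-(4-methylpent-4-en-1-yl)-4-(prop-2-en-1-yl)cyclohex-1-en-1-olate | [Li]OC1=C[C@@](C)(CCCC(C)=C)[C@H](CC=C)CC1 | intermediate (not isolated)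
16 | (3S,4S)-4-allyl-2-[(3S)-5-(tert-butyldimethylsilyloxy)-3-methylpentyl]-3-methyl-3-(4-methylpent-4-en-1-yl)cyclohexan-1-one, C2 (labdane C9) epimer mixture | O=C1CC[C@@H](CC=C)[C@](C)(CCCC(C)=C)C1CC[C@H](C)CCO[Si](C)(C)C(C)(C)C | intermediate
17 | (3S,4S)-2-[(3S)-5-(tert-butyldimethylsilyloxy)-3-methylpentyl]-3-methyl-3-(4-methylpent-4-en-1-yl)-4-[(E)-prop-1-en-1-yl]cyclohexan-1-one, C2 epimer mixture | O=C1CC[C@@H](/C=C/C)[C@](C)(CCCC(C)=C)C1CC[C@H](C)CCO[Si](C)(C)C(C)(C)C | intermediate
18 | (13S)-15-(tert-butyldimethylsilyloxy)-A-homo-17-norlabd-4(18)-en-8-one, C18 in the seven-membered ring between C5 and C4, trans-fused (5α-H, 10β-CH3), C9 epimer mixture | O=C1CC[C@H]2C=C(C)CCC[C@]2(C)C1CC[C@H](C)CCO[Si](C)(C)C(C)(C)C | intermediate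
19 | (13S)-15-(tert-butyldimethylsilyloxy)-A-homo-17-norlabd-4(18)-en-8-one, 5α-H, 9α-H (9β chain), 10β-CH3 | O=C1CC[C@H]2C=C(C)CCC[C@]2(C)[C@H]1CC[C@H](C)CCO[Si](C)(C)C(C)(C)C | intermediate
20 | (13S)-4α,18α-epoxy-15-(tert-butyldimethylsilyloxy)-A-homo-17-norlabdan-8-one | O=C1CC[C@H]2[C@@H]3O[C@]3(C)CCC[C@]2(C)[C@H]1CC[C@H](C)CCO[Si](C)(C)C(C)(C)C | intermediate
21 | (13S)-15-(tert-butyldimethylsilyloxy)-8-oxo-17-norlabdan-18-al (4β-CH3, 4α-CHO) | O=C1CC[C@@H]2[C@](C)(CCC[C@@]2(C)C=O)[C@H]1CC[C@H](C)CCO[Si](C)(C)C(C)(C)C | intermediate
22 | (13S)-15-(tert-butyldimethylsilyloxy)-8-oxo-17-norlabdan-18-oic acid | O=C1CC[C@@H]2[C@](C)(CCC[C@@]2(C)C(=O)O)[C@H]1CC[C@H](C)CCO[Si](C)(C)C(C)(C)C | intermediate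
23 | (13S)-15-(tert-butyldimethylsilyloxy)labd-8(17)-en-18-oic acid | C=C1CC[C@@H]2[C@](C)(CCC[C@@]2(C)C(=O)O)[C@H]1CC[C@H](C)CCO[Si](C)(C)C(C)(C)C | intermediate
24 | (13S)-15-hydroxylabd-8(17)-en-18-oic acid | C=C1CC[C@@H]2[C@](C)(CCC[C@@]2(C)C(=O)O)[C@H]1CC[C@H](C)CCO | intermediate (not isolated)
25 | (13S)-15-acetoxylabd-8(17)-en-18-oic acid (CNP0401865.1) | C=C1CC[C@@H]2[C@](C)(CCC[C@@]2(C)C(=O)O)[C@H]1CC[C@H](C)CCOC(C)=O | target

## Step count and least certain steps

Total: 16 steps. Longest linear sequence: 13 steps (steps 4–16, from 6 and 7 to 25); the side chain 5 takes 3 steps (steps 1–3).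

**Step 13 (key step).** The ionised epoxide may collapse by 1,2-hydride shift from C18 instead of by migration of C5. If the cation becomes free, the shift may also lose its stereospecificity, or a proton may be lost to give an allylic alcohol. The fallback replaces the cationic shift by a halohydrin semipinacol in which only the ring bond can be anti to the leaving group. It sets out from 19 and presupposes, as the main line does, that electrophiles attack the α face. NBS in wet THF should give the 18α-bromo-4β-hydroxy-15-(tert-butyldimethylsilyloxy)-A-homo-17-norlabdan-8-one F1 (water opens the α-bromonium ion at the tertiary carbon). K2CO3 in methanol should close it to the 4β,18β-epoxy-15-(tert-butyldimethylsilyloxy)-A-homo-17-norlabdan-8-one F2. MgBr2·OEt2 should open F2 at C4 with inversion to the bromomagnesium alkoxide of the 4α-bromo-18β-hydroxy-15-(tert-butyldimethylsilyloxy)-A-homo-17-norlabdan-8-one F3. In F3 the bromide and H18 are cis and cannot become antiperiplanar, so on warming only the C18–C5 bond (or the oxygen, which merely returns F2) can displace bromide. C5 then enters C4 from the β face, as in the main line, and the sequence comes back to the route at 21.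

**Step 8.** C-alkylation of the hindered enolate by an unactivated iodide may be slow. Proton exchange between enolate and product would then lead to alkylation at C7 or to double alkylation. The fallback builds the C9–C11 bond by aldol chemistry; it sets out from 14 and 5. Oxidation of 5 with trimethylamine N-oxide in DMSO should give the (R)-5-(tert-butyldimethylsilyloxy)-3-methylpentanal F4. A Mukaiyama aldol addition of 14 to F4 (TiCl4, CH2Cl2, −78 °C) should give the β-hydroxy ketone (aldol adduct) F5. Mesylation and elimination with DBU should give the 2-alkylidene ketone F6. Conjugate reduction with [(Ph3P)CuH]6, with protonation of the enolate anti to C20, comes back to the route at 16, enriched in the wanted C9 epimer.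

**Step 12.** The peracid may attack the β face if the seven-membered ring prefers a conformation other than the chair, and prolonged exposure may start Baeyer–Villiger oxidation of the ketone. The fallback introduces the oxygen anti to the electrophile, so it inverts whatever face preference the alkene has, and uses no peracid. It sets out from 19. NBS in wet THF on the face that the peracid preferred should give the 18β-bromo-4α-hydroxy-15-(tert-butyldimethylsilyloxy)-A-homo-17-norlabdan-8-one F7. K2CO3 in methanol should close it from the α side and come back to the route at 20.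

**Step 3.** The radical chain may be inefficient for a primary acid, and acid or iodine may remove the silyl group. The fallback removes the carbon by a second ozonolysis; it sets out from 2. Ozonolysis with PPh3 work-up should give isolated 3. TMSCl, Et3N and DMF should convert it into the trimethylsilyl enol ether of 3 F8. Ozonolysis of F8 with NaBH4 work-up should give the (S)-5-(tert-butyldimethylsilyloxy)-3-methylpentan-1-ol F9. I2, PPh3 and imidazole come back to the route at 5.

**Step 15.** Methylenation of the hindered ketone may stall if the free acid destroys too much reagent or the ketone enolises. The fallback is a Peterson olefination; it sets out from 22. After deprotonation of the acid, Me3SiCH2Li with CeCl3 in THF at −78 °C should add to the ketone and give the 8-hydroxy-8-(trimethylsilylmethyl)-15-(tert-butyldimethylsilyloxy)-17-norlabdan-18-oic acid F10. Elimination with KH in THF comes back to the route at 23.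

## Further compounds

F1 | step 13 | (13S)-18α-bromo-4β-hydroxy-15-(tert-butyldimethylsilyloxy)-A-homo-17-norlabdan-8-one | O=C1CC[C@H]2[C@H](Br)[C@@](C)(O)CCC[C@]2(C)[C@H]1CC[C@H](C)CCO[Si](C)(C)C(C)(C)C
F2 | step 13 | (13S)-4β,18β-epoxy-15-(tert-butyldimethylsilyloxy)-A-homo-17-norlabdan-8-one | O=C1CC[C@H]2[C@H]3O[C@@]3(C)CCC[C@]2(C)[C@H]1CC[C@H](C)CCO[Si](C)(C)C(C)(C)C
F3 | step 13 | (13S)-4α-bromo-18β-hydroxy-15-(tert-butyldimethylsilyloxy)-A-homo-17-norlabdan-8-one (used as its bromomagnesium alkoxide) | O=C1CC[C@H]2[C@@H](O)[C@](C)(Br)CCC[C@]2(C)[C@H]1CC[C@H](C)CCO[Si](C)(C)C(C)(C)C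
F4 | step 8 | (R)-5-(tert-butyldimethylsilyloxy)-3-methylpentanal | O=CC[C@H](C)CCO[Si](C)(C)C(C)(C)C
F5 | step 8 | (3S,4S)-4-allyl-2-[(3R)-5-(tert-butyldimethylsilyloxy)-1-hydroxy-3-methylpentyl]-3-methyl-3-(4-methylpent-4-en-1-yl)cyclohexan-1-one (carbinol and C2 epimers) | O=C1CC[C@@H](CC=C)[C@](C)(CCCC(C)=C)C1C(O)C[C@H](C)CCO[Si](C)(C)C(C)(C)C
F6 | step 8 | (3S,4S)-4-allyl-2-[(3S)-5-(tert-butyldimethylsilyloxy)-3-methylpentylidene]-3-methyl-3-(4-methylpent-4-en-1-yl)cyclohexan-1-one (either alkene geometry) | O=C1CC[C@@H](CC=C)[C@](C)(CCCC(C)=C)C1=CC[C@H](C)CCO[Si](C)(C)C(C)(C)C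
F7 | step 12 | (13S)-18β-bromo-4α-hydroxy-15-(tert-butyldimethylsilyloxy)-A-homo-17-norlabdan-8-one | O=C1CC[C@H]2[C@@H](Br)[C@](C)(O)CCC[C@]2(C)[C@H]1CC[C@H](C)CCO[Si](C)(C)C(C)(C)C
F8 | step 3 | (S)-tert-butyldimethyl{[3-methyl-6-(trimethylsilyloxy)hex-5-en-1-yl]oxy}silane (E/Z mixture) | C[Si](C)(C)OC=CC[C@H](C)CCO[Si](C)(C)C(C)(C)C
F9 | step 3 | (S)-5-(tert-butyldimethylsilyloxy)-3-methylpentan-1-ol | OCC[C@H](C)CCO[Si](C)(C)C(C)(C)C
F10 | step 15 | (13S)-8-hydroxy-8-(trimethylsilylmethyl)-15-(tert-butyldimethylsilyloxy)-17-norlabdan-18-oic acid (C8 epimers) | C[Si](C)(C)CC1(O)CC[C@@H]2[C@](C)(CCC[C@@]2(C)C(=O)O)[C@H]1CC[C@H](C)CCO[Si](C)(C)C(C)(C)C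
A1 | alternative 1 | methyl 8,8-ethylenedioxy-15-(tert-butyldimethylsilyloxy)-17-norlabd-1-en-18-oate | C12(OCCO1)CC[C@@H]3[C@](C)(C=CC[C@@]3(C)C(=O)OC)[C@H]2CC[C@H](C)CCO[Si](C)(C)C(C)(C)C
A2 | alternative 1 | methyl (2E,8E)-7-[(3S)-5-(tert-butyldimethylsilyloxy)-3-methylpentyl]-6,6-ethylenedioxy-2,8-dimethylundeca-2,8,10-trienoate (C7 as C9 of the target) | COC(=O)/C(C)=C/CCC1(OCCO1)[C@H](CC[C@H](C)CCO[Si](C)(C)C(C)(C)C)/C(C)=C/C=C
A3 | alternative 2 | cis-fused adduct, labdane numbering: 18-(tert-butyldimethylsilyloxy)-7-methoxy-4,10-dimethyl bicyclic 2,7-diene-6,9-dione, 5β-H | C1=C(OC)C(=O)[C@H]2[C@](C)(CC=C[C@@]2(C)CO[Si](C)(C)C(C)(C)C)C1=O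
A4 | alternative 2 | 2-methoxy-5-methyl-1,4-benzoquinone | COC1=CC(=O)C(C)=CC1=O
A5 | alternative 2 | (E)-tert-butyldimethyl[(2-methylpenta-2,4-dien-1-yl)oxy]silane | C=C/C=C(\C)CO[Si](C)(C)C(C)(C)C
A6 | alternative 3 | methyl (13S)-15-(tert-butyldimethylsilyloxy)labd-8(17)-en-18-oate | C=C1CC[C@@H]2[C@](C)(CCC[C@@]2(C)C(=O)OC)[C@H]1CC[C@H](C)CCO[Si](C)(C)C(C)(C)C
A7 | alternative 3 | dehydroabietic acid | CC(C)c1ccc2c(c1)CC[C@@H]1[C@]2(C)CCC[C@@]1(C)C(=O)O
A8 | alternative 3 | methyl (13S)-15-(tert-butyldimethylsilyloxy)-9-(phenoxythiocarbonyloxy)-8,9-secolabd-8(17)-yn-18-oate (C9 epimers) | C#CCC[C@@H]1[C@](C)(CCC[C@@]1(C)C(=O)OC)C(OC(=S)Oc1ccccc1)CC[C@H](C)CCO[Si](C)(C)C(C)(C)C
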